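**Retrosynthetic overview**

1. Feature: the ring C3/C4 oxirane is a masked trisubstituted C3=C4 alkene. Without it, the carbocycle C1–C6 opens between C3 and C4 to a chain whose all-cis C6/C1/C2 triad is a syn-aldol (C6/C1) plus anti-diol (C1/C2) pattern.
2. Late stage: C3/C4 oxirane from C2–OH-directed epoxidation; C8 angelate and C1 (R)-2-methylbutanoate by esterification; C7–C8 by Ni/Cr coupling of a C7 enol triflate with a C8–C11 epoxy aldehyde.
3. Core: cyclohexene C1–C6 by ring-closing metathesis that forms C3=C4 from an acyclic 1,7-diene Weinreb amide.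
4. Diene: Evans syn aldol of a pent-4-enoyl oxazolidinone with an (S)-α-silyloxy isopropenyl aldehyde made from (R)-glyceraldehyde acetonide.
5. Ring order: side-chain oxirane (on the C8–C11 fragment), then the cyclohexene (metathesis), then the ring oxirane in the last step.

Key step: step 12

Remarks. Locants: ring C1 (acyloxy), C2 (OH), C3 (methyl), C4, C5, C6 (side chain); chain C7(=C14H2), C8 (angelate), C9, C10/C11 (oxirane). TBS = tert-butyldimethylsilyl, TES = triethylsilyl; TBSO and TESO are the corresponding silyloxy groups. Assumption: the 2-methylbutanoate is R as drawn, so commercial (R)-2-methylbutanoic acid is used. The entry's bis-TBS precursor is changed to C1-OTES/C2-OTBS so that C1 can be freed first.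

**Route**

Step 1
Reactants: 1 (R)-2,3-O-isopropylideneglyceraldehyde
Product: 2 1-[(4R)-2,2-dimethyl-1,3-dioxolan-4-yl]ethan-1-ol (both carbinol epimers)
Conditions: MeMgBr, Et2O, −78 to 0 °C; aq. NH4Cl
Reagents that add atoms: methylmagnesium bromide, C[Mg]Br
Why: Grignard addition to the aldehyde; the new carbinol centre is oxidised away in step 2, so its configuration does not matter, and the dioxolane centre (the later C2) is untouched.

Step 2
Reactants: 2 1-[(4R)-2,2-dimethyl-1,3-dioxolan-4-yl]ethan-1-ol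
Product: 3 1-[(4R)-2,2-dimethyl-1,3-dioxolan-4-yl]ethan-1-one
Conditions: Dess–Martin periodinane, CH2Cl2, 0 °C to rt
Reagents that add atoms: none
Why: Dess–Martin oxidation of the secondary alcohol under neutral conditions that do not enolise the α-alkoxy ketone, so the dioxolane centre keeps its configuration.

Step 3
Reactants: 3 1-[(4R)-2,2-dimethyl-1,3-dioxolan-4-yl]ethan-1-one
Product: 4 (4S)-2,2-dimethyl-4-(prop-1-en-2-yl)-1,3-dioxolane
Conditions: Ph3PCH3Br, KOt-Bu, THF, 0 °C; then 3, −78 to 0 °C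
Reagents that add atoms: methyltriphenylphosphonium bromide, C[P+](c1ccccc1)(c1ccccc1)c1ccccc1.[Br-]
Why: Wittig methylenation installs the isopropenyl group (C3 with its methyl) regiospecifically; the preformed ylide is consumed at low temperature before it can epimerise the α-alkoxy centre, whose descriptor becomes S only through the priority rules.

Step 4
Reactants: 4 (4S)-2,2-dimethyl-4-(prop-1-en-2-yl)-1,3-dioxolane
Product: 5 (2S)-3-methylbut-3-ene-1,2-diol
Conditions: AcOH/H2O (4:1), rt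
Reagents that add atoms: none
Why: Acid-catalysed acetal hydrolysis frees the diol without touching the allylic stereocentre, since no C–O bond at that carbon is broken.

Step 5
Reactants: 5 (2S)-3-methylbut-3-ene-1,2-diol
Product: 6 (2S)-1,2-bis(TBSO)-3-methylbut-3-ene
Conditions: TBSCl, imidazole, DMF, rt
Reagents that add atoms: tert-butyldimethylsilyl chloride, CC(C)(C)[Si](C)(C)Cl
Why: Imidazole-promoted silylation of both hydroxyls; exhaustive protection avoids any regiochemical question at this stage.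

Step 6
Reactants: 6 (2S)-1,2-bis(TBSO)-3-methylbut-3-ene
Product: 7 (2S)-2-(TBSO)-3-methylbut-3-en-1-ol
Conditions: HF·pyridine, pyridine, THF, 0 °C
Reagents that add atoms: none
Why: Selective desilylation: the unhindered primary silyl ether is cleaved much faster by buffered fluoride than the secondary allylic one, which leaves the C2 oxygen protected.

Step 7
Reactants: 7 (2S)-2-(TBSO)-3-methylbut-3-en-1-ol
Product: 8 (2S)-2-(TBSO)-3-methylbut-3-enal
Conditions: Dess–Martin periodinane, pyridine, CH2Cl2, 0 °C; used crude at once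
Reagents that add atoms: none
Why: Dess–Martin oxidation under buffered, non-basic conditions should give the α-silyloxy β,γ-unsaturated aldehyde without epimerisation or migration of the alkene into conjugation.

Step 8
Reactants: 9 (4R)-4-benzyl-1,3-oxazolidin-2-one; 10 pent-4-enoyl chloride
Product: 11 (4R)-4-benzyl-3-(pent-4-enoyl)-1,3-oxazolidin-2-one
Conditions: Et3N, DMAP (cat.), CH2Cl2, 0 °C to rt
Reagents that add atoms: none
Why: DMAP-catalysed N-acylation of the oxazolidinone with the acid chloride; the auxiliary centre is not involved.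

Step 9
Reactants: 11 (4R)-4-benzyl-3-(pent-4-enoyl)-1,3-oxazolidin-2-one; 8 (2S)-2-(TBSO)-3-methylbut-3-enal
Product: 14 (4R)-4-benzyl-3-[(2R,3R,4S)-2-allyl-3-hydroxy-5-methyl-4-(TBSO)hex-5-enoyl]-1,3-oxazolidin-2-one, via dibutylboron Z-enolate 12 (not isolated), via dibutylboron aldolate 13 (not isolated)
Conditions: Bu2BOTf, i-Pr2NEt, CH2Cl2, −78 to 0 °C; then 8, −78 to 0 °C; pH 7 buffer, MeOH, H2O2, 0 °C
Reagents that add atoms: none
Why: Evans syn-aldol reaction: the Z-boron enolate reacts through a Zimmerman–Traxler chair in which the (R)-benzyl auxiliary sets the two new centres 2R,3R (later C6 and C1, syn), and Cornforth/polar Felkin–Anh addition to the (S)-α-silyloxy aldehyde gives the 3,4-anti relation, so auxiliary and aldehyde are matched.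

Step 10
Reactants: 14 (4R)-4-benzyl-3-[(2R,3R,4S)-2-allyl-3-hydroxy-5-methyl-4-(TBSO)hex-5-enoyl]-1,3-oxazolidin-2-one
Product: 15 (2R,3R,4S)-2-allyl-3-hydroxy-N-methoxy-N,5-dimethyl-4-(TBSO)hex-5-enamide
Conditions: MeNHOMe·HCl, AlMe3, CH2Cl2, −20 to 0 °C; aq. KNaC4H4O6 (potassium sodium tartrate)
Reagents that add atoms: N,O-dimethylhydroxylamine hydrochloride, CNOC.Cl
Why: Aluminium amide transamidation (Weinreb amide formation), assisted by the free β-hydroxyl, removes the auxiliary under conditions that should not epimerise the α-centre.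

Step 11
Reactants: 15 (2R,3R,4S)-2-allyl-3-hydroxy-N-methoxy-N,5-dimethyl-4-(TBSO)hex-5-enamide
Product: 16 (2R,3R,4S)-2-allyl-N-methoxy-N,5-dimethyl-4-(TBSO)-3-(TESO)hex-5-enamide
Conditions: TESOTf, 2,6-lutidine, CH2Cl2, −78 to 0 °C
Reagents that add atoms: triethylsilyl trifluoromethanesulfonate, CC[Si](CC)(CC)OS(=O)(=O)C(F)(F)F
Why: Silylation with a silyl triflate protects the hindered C1 hydroxyl with a group that is more acid-labile than the C2 TBS ether, which differentiates the two oxygens for the end game.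

Step 12
Reactants: 16 (2R,3R,4S)-2-allyl-N-methoxy-N,5-dimethyl-4-(TBSO)-3-(TESO)hex-5-enamide
Product: 17 (1R,5S,6R)-N-methoxy-N,4-dimethyl-5-(TBSO)-6-(TESO)cyclohex-3-ene-1-carboxamide
Conditions: second-generation Grubbs catalyst (H2IMes)(PCy3)Cl2Ru=CHPh (5 mol%), CH2Cl2 (0.005 M), 40 °C, argon sparge
Reagents that add atoms: none
Why: Ring-closing olefin metathesis by the Chauvin mechanism: the ruthenium benzylidene first exchanges with the unhindered monosubstituted C4 alkene, the C4 alkylidene so formed adds across the isopropenyl C3=CH2 bond in an intramolecular [2+2] step, and cycloreversion of the ruthenacyclobutane gives the C3=C4 bond and a ruthenium methylidene that continues the cycle. The closest known reaction type is the ring-closing metathesis of 1,7-dienes carrying one 1,1-disubstituted alkene to trisubstituted cyclohexenes with second-generation ruthenium catalysts. The carbocycle C1–C6 closes as an unstrained six-membered ring through the C3/C4 metallacycle, and loss of ethene makes the closure irreversible. No stereocentre is created; C2 (from the glyceraldehyde) and C6/C1 (from step 9) sit on sp3 carbons that the catalyst does not touch, and their acyclic syn/anti relations become the all-cis ring triad. The selectivity needed is ring closure versus intermolecular metathesis at the terminal alkene, and it is secured by high dilution, by the 1,7-spacing of the only two alkenes in the molecule and by the low tendency of the 1,1-disubstituted alkene to homodimerise.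

Step 13
Reactants: 17 (1R,5S,6R)-N-methoxy-N,4-dimethyl-5-(TBSO)-6-(TESO)cyclohex-3-ene-1-carboxamide
Product: 18 1-[(1R,5S,6R)-4-methyl-5-(TBSO)-6-(TESO)cyclohex-3-en-1-yl]ethan-1-one
Conditions: MeMgBr, THF, 0 °C; aq. NH4Cl
Reagents that add atoms: methylmagnesium bromide, C[Mg]Br
Why: Weinreb ketone synthesis: the chelated adduct resists over-addition and releases the methyl ketone (C7 with C14) only on work-up, so C6 should stay configurationally intact.

Step 14
Reactants: 18 1-[(1R,5S,6R)-4-methyl-5-(TBSO)-6-(TESO)cyclohex-3-en-1-yl]ethan-1-one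
Product: 20 1-[(1R,5S,6R)-4-methyl-5-(TBSO)-6-(TESO)cyclohex-3-en-1-yl]ethenyl trifluoromethanesulfonate, via potassium enolate 19 (not isolated)
Conditions: KN(SiMe3)2, THF, −78 °C; then Comins' reagent, −78 to −40 °C
Reagents that add atoms: N-(5-chloropyridin-2-yl)-1,1,1-trifluoro-N-(trifluoromethanesulfonyl)methanesulfonamide (Comins' reagent), FC(F)(F)S(=O)(=O)N(c1ccc(Cl)cn1)S(=O)(=O)C(F)(F)F
Why: Kinetic enolisation and O-triflation: at −78 °C the hindered amide base removes a proton from the methyl group (C14) and not the tertiary C6–H, so C6 is not epimerised and the C1 silyloxy group is not eliminated, and the triflimide traps the enolate on oxygen.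

Step 15
Reactants: 20 1-[(1R,5S,6R)-4-methyl-5-(TBSO)-6-(TESO)cyclohex-3-en-1-yl]ethenyl trifluoromethanesulfonate
Product: 21 1-[(1R,5S,6R)-6-hydroxy-4-methyl-5-(TBSO)cyclohex-3-en-1-yl]ethenyl trifluoromethanesulfonate
Conditions: pyridinium p-toluenesulfonate (cat.), MeOH/CH2Cl2 (1:1), 0 °C to rt
Reagents that add atoms: none
Why: Acid-catalysed methanolysis cleaves the triethylsilyl ether far faster than the TBS ether, freeing only the C1 hydroxyl; the enol triflate is stable to this weak acid.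

Step 16
Reactants: 21 1-[(1R,5S,6R)-6-hydroxy-4-methyl-5-(TBSO)cyclohex-3-en-1-yl]ethenyl trifluoromethanesulfonate; 22 (2R)-2-methylbutanoic acid
Product: 23 (1R,2S,6R)-3-methyl-2-(TBSO)-6-[1-(trifluoromethanesulfonyloxy)ethenyl]cyclohex-3-en-1-yl (2R)-2-methylbutanoate
Conditions: DCC, DMAP, CH2Cl2, 0 °C to rt
Reagents that add atoms: none
Why: Steglich esterification of the hindered C1 hydroxyl; the acylpyridinium pathway does not enolise the acid, so its (R) α-centre is kept.

Step 17
Reactants: 24 4-methylpent-3-en-1-ol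
Product: 25 2-[(2R)-3,3-dimethyloxiran-2-yl]ethan-1-ol
Conditions: D-fructose-derived Shi ketone (1,2:4,5-di-O-isopropylidene-β-D-erythro-2,3-hexodiulo-2,6-pyranose, 0.3 equiv), KHSO5 (as Oxone), K2CO3, Bu4NHSO4 (cat.), aq. Na2B4O7 buffer, MeCN/CH2(OMe)2, 0 °C
Reagents that add atoms: potassium peroxymonosulfate, [K+].[O-]S(=O)(=O)OO
Why: Shi asymmetric epoxidation: the chiral dioxirane transfers oxygen to the trisubstituted alkene through a spiro transition state, and the D-fructose-derived ketone delivers it to the face that gives the R configuration at C10.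

Step 18
Reactants: 25 2-[(2R)-3,3-dimethyloxiran-2-yl]ethan-1-ol
Product: 26 2-[(2R)-3,3-dimethyloxiran-2-yl]acetaldehyde
Conditions: Dess–Martin periodinane, pyridine, CH2Cl2, 0 °C; used crude at once
Reagents that add atoms: none
Why: Dess–Martin oxidation buffered with pyridine is neutral enough to avoid β-elimination of the β,γ-epoxy aldehyde and opening of the oxirane; C10 is untouched.

Step 19
Reactants: 23 (1R,2S,6R)-3-methyl-2-(TBSO)-6-[1-(trifluoromethanesulfonyloxy)ethenyl]cyclohex-3-en-1-yl (2R)-2-methylbutanoate; 26 2-[(2R)-3,3-dimethyloxiran-2-yl]acetaldehyde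
Product: 27 (1R,2S,6S)-6-{(3S)-4-[(2R)-3,3-dimethyloxiran-2-yl]-3-hydroxybut-1-en-2-yl}-3-methyl-2-(TBSO)cyclohex-3-en-1-yl (2R)-2-methylbutanoate
Conditions: CrCl2, Et3N, chiral ligand N-[2-(4-isopropyl-4,5-dihydrooxazol-2-yl)-6-methylphenyl]methanesulfonamide, THF, rt; then NiCl2 (cat.), 23, 26 (excess), rt
Reagents that add atoms: none
Why: Nozaki–Hiyama–Kishi coupling: zerovalent nickel inserts into the alkenyl C–OTf bond, the alkenyl group passes to chromium and adds to the aldehyde, and the chiral sulfonamide-oxazoline on chromium should direct it to the Re face to set C8 as S (the ligand antipode that gives this sense is fixed in a pilot run), while the non-basic medium spares the epoxy aldehyde, the ester and the silyl ether.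

Step 20
Reactants: 27 (1R,2S,6S)-6-{(3S)-4-[(2R)-3,3-dimethyloxiran-2-yl]-3-hydroxybut-1-en-2-yl}-3-methyl-2-(TBSO)cyclohex-3-en-1-yl (2R)-2-methylbutanoate; 28 angelic acid [(2Z)-2-methylbut-2-enoic acid]
Product: 30 (1R,2S,6S)-6-{(3S)-3-[(2Z)-2-methylbut-2-enoyloxy]-4-[(2R)-3,3-dimethyloxiran-2-yl]but-1-en-2-yl}-3-methyl-2-(TBSO)cyclohex-3-en-1-yl (2R)-2-methylbutanoate, via angelic 2,4,6-trichlorobenzoic anhydride 29 (not isolated)
Conditions: 28, 2,4,6-trichlorobenzoyl chloride, Et3N, toluene, rt; then 27, 80 °C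
Reagents that add atoms: none
Why: Yamaguchi esterification through the preformed mixed anhydride without DMAP, which acylates hindered secondary alcohols with angelic acid without Z-to-E isomerisation to the tiglate; no stereocentre is touched.

Step 21
Reactants: 30 (1R,2S,6S)-6-{(3S)-3-[(2Z)-2-methylbut-2-enoyloxy]-4-[(2R)-3,3-dimethyloxiran-2-yl]but-1-en-2-yl}-3-methyl-2-(TBSO)cyclohex-3-en-1-yl (2R)-2-methylbutanoate
Product: 31 (1R,2S,6S)-6-{(3S)-3-[(2Z)-2-methylbut-2-enoyloxy]-4-[(2R)-3,3-dimethyloxiran-2-yl]but-1-en-2-yl}-2-hydroxy-3-methylcyclohex-3-en-1-yl (2R)-2-methylbutanoate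
Conditions: HF·pyridine, pyridine, THF, 0 °C to rt
Reagents that add atoms: none
Why: Fluoride-mediated desilylation buffered with pyridine removes the allylic TBS ether; under these weakly acidic conditions the oxirane and both esters should survive and the C1 acyl group should not migrate to C2.

Step 22
Reactants: 31 (1R,2S,6S)-6-{(3S)-3-[(2Z)-2-methylbut-2-enoyloxy]-4-[(2R)-3,3-dimethyloxiran-2-yl]but-1-en-2-yl}-2-hydroxy-3-methylcyclohex-3-en-1-yl (2R)-2-methylbutanoate
Product: 32 CNP0181486.1 (target; 1R,2R,3R,4S,6S,8S,10R with the locants above; ester 2R; angelate Z)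
Conditions: VO(acac)2 (cat.), t-BuOOH, CH2Cl2, 0 °C to rt
Reagents that add atoms: tert-butyl hydroperoxide, CC(C)(C)OO
Why: Vanadium-catalysed hydroxyl-directed epoxidation: the C2 hydroxyl binds the vanadium peroxide and delivers oxygen to the syn face of the adjacent C3=C4 alkene, setting C3 (R) and C4 (S) cis to C2–OH, while the C7=C14 alkene and the angelate, which have no allylic hydroxyl, should not react.

**Compound list**

1 | (R)-2,3-O-isopropylideneglyceraldehyde | O=C[C@H]1COC(C)(C)O1 | starting material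
2 | 1-[(4R)-2,2-dimethyl-1,3-dioxolan-4-yl]ethan-1-ol (both carbinol epimers) | CC(O)[C@H]1COC(C)(C)O1 | intermediate
3 | 1-[(4R)-2,2-dimethyl-1,3-dioxolan-4-yl]ethan-1-one | CC(=O)[C@H]1COC(C)(C)O1 | intermediate
4 | (4S)-2,2-dimethyl-4-(prop-1-en-2-yl)-1,3-dioxolane | C=C(C)[C@H]1COC(C)(C)O1 | intermediate
5 | (2S)-3-methylbut-3-ene-1,2-diol | C=C(C)[C@H](O)CO | intermediate
6 | (2S)-1,2-bis(TBSO)-3-methylbut-3-ene | C=C(C)[C@H](O[Si](C)(C)C(C)(C)C)CO[Si](C)(C)C(C)(C)C | intermediate
7 | (2S)-2-(TBSO)-3-methylbut-3-en-1-ol | C=C(C)[C@H](O[Si](C)(C)C(C)(C)C)CO | intermediate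
8 | (2S)-2-(TBSO)-3-methylbut-3-enal | C=C(C)[C@H](O[Si](C)(C)C(C)(C)C)C=O | intermediate
9 | (4R)-4-benzyl-1,3-oxazolidin-2-one | O=C1N[C@H](Cc2ccccc2)CO1 | starting material
10 | pent-4-enoyl chloride | C=CCCC(=O)Cl | starting material
11 | (4R)-4-benzyl-3-(pent-4-enoyl)-1,3-oxazolidin-2-one | C=CCCC(=O)N1[C@H](Cc2ccccc2)COC1=O | intermediate
12 | dibutylboron Z-enolate of 11 | CCCCB(CCCC)O/C(=C\CC=C)N1[C@H](Cc2ccccc2)COC1=O | intermediate (not isolated)
13 | dibutylboron aldolate of 14 | C=CC[C@@H](C(=O)N1[C@H](Cc2ccccc2)COC1=O)[C@@H](OB(CCCC)CCCC)[C@@H](O[Si](C)(C)C(C)(C)C)C(C)=C | intermediate (not isolated)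
14 | (4R)-4-benzyl-3-[(2R,3R,4S)-2-allyl-3-hydroxy-5-methyl-4-(TBSO)hex-5-enoyl]-1,3-oxazolidin-2-one | C=CC[C@@H](C(=O)N1[C@H](Cc2ccccc2)COC1=O)[C@@H](O)[C@@H](O[Si](C)(C)C(C)(C)C)C(C)=C | intermediate
15 | (2R,3R,4S)-2-allyl-3-hydroxy-N-methoxy-N,5-dimethyl-4-(TBSO)hex-5-enamide | C=CC[C@@H](C(=O)N(C)OC)[C@@H](O)[C@@H](O[Si](C)(C)C(C)(C)C)C(C)=C | intermediate
16 | (2R,3R,4S)-2-allyl-N-methoxy-N,5-dimethyl-4-(TBSO)-3-(TESO)hex-5-enamide (metathesis precursor) | C=CC[C@@H](C(=O)N(C)OC)[C@@H](O[Si](CC)(CC)CC)[C@@H](O[Si](C)(C)C(C)(C)C)C(C)=C | intermediate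
17 | (1R,5S,6R)-N-methoxy-N,4-dimethyl-5-(TBSO)-6-(TESO)cyclohex-3-ene-1-carboxamide (metathesis product) | CON(C)C(=O)[C@@H]1CC=C(C)[C@H](O[Si](C)(C)C(C)(C)C)[C@@H]1O[Si](CC)(CC)CC | intermediate
18 | 1-[(1R,5S,6R)-4-methyl-5-(TBSO)-6-(TESO)cyclohex-3-en-1-yl]ethan-1-one | CC(=O)[C@@H]1CC=C(C)[C@H](O[Si](C)(C)C(C)(C)C)[C@@H]1O[Si](CC)(CC)CC | intermediate
19 | potassium enolate of 18 (C7=C14) | [K+].[O-]C(=C)[C@@H]1CC=C(C)[C@H](O[Si](C)(C)C(C)(C)C)[C@@H]1O[Si](CC)(CC)CC | intermediate (not isolated)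
20 | 1-[(1R,5S,6R)-4-methyl-5-(TBSO)-6-(TESO)cyclohex-3-en-1-yl]ethenyl trifluoromethanesulfonate | C=C(OS(=O)(=O)C(F)(F)F)[C@@H]1CC=C(C)[C@H](O[Si](C)(C)C(C)(C)C)[C@@H]1O[Si](CC)(CC)CC | intermediate
21 | 1-[(1R,5S,6R)-6-hydroxy-4-methyl-5-(TBSO)cyclohex-3-en-1-yl]ethenyl trifluoromethanesulfonate | C=C(OS(=O)(=O)C(F)(F)F)[C@@H]1CC=C(C)[C@H](O[Si](C)(C)C(C)(C)C)[C@@H]1O | intermediate
22 | (2R)-2-methylbutanoic acid | CC[C@@H](C)C(=O)O | starting material
23 | (1R,2S,6R)-3-methyl-2-(TBSO)-6-[1-(trifluoromethanesulfonyloxy)ethenyl]cyclohex-3-en-1-yl (2R)-2-methylbutanoate | C=C(OS(=O)(=O)C(F)(F)F)[C@@H]1CC=C(C)[C@H](O[Si](C)(C)C(C)(C)C)[C@@H]1OC(=O)[C@H](C)CC | intermediate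
24 | 4-methylpent-3-en-1-ol | CC(C)=CCCO | starting material
25 | 2-[(2R)-3,3-dimethyloxiran-2-yl]ethan-1-ol | OCC[C@H]1OC1(C)C | intermediate
26 | 2-[(2R)-3,3-dimethyloxiran-2-yl]acetaldehyde | O=CC[C@H]1OC1(C)C | intermediate
27 | (1R,2S,6S)-6-{(3S)-4-[(2R)-3,3-dimethyloxiran-2-yl]-3-hydroxybut-1-en-2-yl}-3-methyl-2-(TBSO)cyclohex-3-en-1-yl (2R)-2-methylbutanoate | C=C([C@H](C[C@H]1OC1(C)C)O)[C@@H]1CC=C(C)[C@H](O[Si](C)(C)C(C)(C)C)[C@@H]1OC(=O)[C@H](C)CC | intermediate
28 | angelic acid [(2Z)-2-methylbut-2-enoic acid] | C/C=C(/C)C(=O)O | starting material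
29 | angelic 2,4,6-trichlorobenzoic anhydride | C/C=C(/C)C(=O)OC(=O)c1c(Cl)cc(Cl)cc1Cl | intermediate (not isolated)
30 | (1R,2S,6S)-6-{(3S)-3-[(2Z)-2-methylbut-2-enoyloxy]-4-[(2R)-3,3-dimethyloxiran-2-yl]but-1-en-2-yl}-3-methyl-2-(TBSO)cyclohex-3-en-1-yl (2R)-2-methylbutanoate | C=C([C@H](C[C@H]1OC1(C)C)OC(=O)/C(C)=C\C)[C@@H]1CC=C(C)[C@H](O[Si](C)(C)C(C)(C)C)[C@@H]1OC(=O)[C@H](C)CC | intermediate
31 | (1R,2S,6S)-6-{(3S)-3-[(2Z)-2-methylbut-2-enoyloxy]-4-[(2R)-3,3-dimethyloxiran-2-yl]but-1-en-2-yl}-2-hydroxy-3-methylcyclohex-3-en-1-yl (2R)-2-methylbutanoate | C=C([C@H](C[C@H]1OC1(C)C)OC(=O)/C(C)=C\C)[C@@H]1CC=C(C)[C@H](O)[C@@H]1OC(=O)[C@H](C)CC | intermediate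
32 | CNP0181486.1 (1R,2R,3R,4S,6S,8S,10R; C1 (2R)-2-methylbutanoate, C2 OH, C3/C4 and C10/C11 oxiranes, C8 angelate, C7=C14H2) | C=C([C@H](C[C@H]1OC1(C)C)OC(=O)/C(C)=C\C)[C@@H]1C[C@@H]2O[C@]2(C)[C@H](O)[C@@H]1OC(=O)[C@H](C)CC | target

**Step count and risks**

Total: 22 steps. Longest linear sequence: 19 steps (steps 1–7, 9–16, 19–22); steps 8, 17 and 18 are on the side branches.

Steps most likely to fail:

1. Step 19 (Ni/Cr coupling). The β,γ-epoxy aldehyde may undergo β-elimination to a γ-hydroxy enal before it couples, the trisubstituted oxirane may be opened by the Lewis-acidic chromium salts, and facial selectivity at C8 may be poor. The fallback installs the oxirane last and sets C8 by a reagent-controlled reduction; it sets out from 23 and comes back at 30. Alcohol 24 is oxidised with Dess–Martin periodinane to 4-methylpent-3-enal F1, which is coupled with 23 under ligand-free CrCl2/NiCl2 conditions in DMSO to the C8-epimeric allylic alcohols F2. Dess–Martin oxidation gives the cross-conjugated enone F3. Corey–Bakshi–Shibata reduction with (R)-2-methyl-CBS-oxazaborolidine and catecholborane in toluene at −78 °C, in which the α-branched alkenyl group acts as the large substituent, should give the 8S alcohol F4. Esterification as in step 20 gives the angelate F5, and Shi epoxidation (ketone of step 17) of C10=C11, the only electron-rich and unhindered trisubstituted alkene, returns to the route at 30.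

2. Step 12 (ring-closing metathesis). Closure onto the hindered isopropenyl group next to the silyloxy centre may be slow, so that intermolecular metathesis to dimers and oligomers, or alkene migration by ruthenium hydrides, takes over. The fallback replaces metathesis by a carbonyl coupling; it sets out from 16 and comes back at 17. Ozonolysis of both alkenes (O3, CH2Cl2/MeOH, −78 °C; PPh3) gives the keto aldehyde F6. Intramolecular pinacol coupling with SmI2 (THF, t-BuOH, −78 °C) closes the six-membered ring between C3 and C4 as the cis-diol F7. 1,1'-Thiocarbonyldiimidazole gives the cyclic thionocarbonate F8, and Corey–Winter olefination with 1,3-dimethyl-2-phenyl-1,3,2-diazaphospholidine at 40 °C gives cyclohexene 17. The C3 and C4 configurations of F7 and F8 do not matter as long as the diol is cis.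

3. Step 20 (angeloylation). Acylation of the hindered allylic C8 hydroxyl may be incomplete, and the activated angelate may isomerise from Z to E (tiglate) at 80 °C. The fallback builds the Z-alkene on the ester; it sets out from 27 and comes back at 30. Alcohol 27 is esterified with 2-[bis(2,2,2-trifluoroethoxy)phosphoryl]propanoic acid (DCC, DMAP, CH2Cl2) to the phosphonopropionate F9, and a Still–Gennari olefination [KN(SiMe3)2, 18-crown-6, THF, −78 °C; acetaldehyde] forms the (Z)-2-methylbut-2-enoate, which is 30.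

**Further compounds**

F1 | step 19 | 4-methylpent-3-enal | CC(C)=CCC=O
F2 | step 19 | (1R,2S,6S)-6-(3-hydroxy-6-methylhepta-1,5-dien-2-yl)-3-methyl-2-(TBSO)cyclohex-3-en-1-yl (2R)-2-methylbutanoate (C8 epimers) | C=C(C(O)CC=C(C)C)[C@@H]1CC=C(C)[C@H](O[Si](C)(C)C(C)(C)C)[C@@H]1OC(=O)[C@H](C)CC
F3 | step 19 | (1R,2S,6S)-3-methyl-6-(6-methyl-3-oxohepta-1,5-dien-2-yl)-2-(TBSO)cyclohex-3-en-1-yl (2R)-2-methylbutanoate | C=C(C(=O)CC=C(C)C)[C@@H]1CC=C(C)[C@H](O[Si](C)(C)C(C)(C)C)[C@@H]1OC(=O)[C@H](C)CC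
F4 | step 19 | (1R,2S,6S)-6-[(3S)-3-hydroxy-6-methylhepta-1,5-dien-2-yl]-3-methyl-2-(TBSO)cyclohex-3-en-1-yl (2R)-2-methylbutanoate | C=C([C@H](CC=C(C)C)O)[C@@H]1CC=C(C)[C@H](O[Si](C)(C)C(C)(C)C)[C@@H]1OC(=O)[C@H](C)CC
F5 | step 19 | (1R,2S,6S)-6-{(3S)-3-[(2Z)-2-methylbut-2-enoyloxy]-6-methylhepta-1,5-dien-2-yl}-3-methyl-2-(TBSO)cyclohex-3-en-1-yl (2R)-2-methylbutanoate | C=C([C@H](CC=C(C)C)OC(=O)/C(C)=C\C)[C@@H]1CC=C(C)[C@H](O[Si](C)(C)C(C)(C)C)[C@@H]1OC(=O)[C@H](C)CC
F6 | step 12 | (2R,3R,4R)-N-methoxy-N-methyl-5-oxo-2-(2-oxoethyl)-4-(TBSO)-3-(TESO)hexanamide | O=CC[C@@H](C(=O)N(C)OC)[C@@H](O[Si](CC)(CC)CC)[C@@H](O[Si](C)(C)C(C)(C)C)C(C)=O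
F7 | step 12 | (1R,5R,6R)-3,4-dihydroxy-N-methoxy-N,4-dimethyl-5-(TBSO)-6-(TESO)cyclohexane-1-carboxamide (cis-3,4-diol) | CON(C)C(=O)[C@@H]1CC(O)C(C)(O)[C@H](O[Si](C)(C)C(C)(C)C)[C@@H]1O[Si](CC)(CC)CC
F8 | step 12 | cyclic 3,4-thionocarbonate of F7 | CON(C)C(=O)[C@@H]1CC2OC(=S)OC2(C)[C@H](O[Si](C)(C)C(C)(C)C)[C@@H]1O[Si](CC)(CC)CC
F9 | step 20 | 8-O-{2-[bis(2,2,2-trifluoroethoxy)phosphoryl]propanoyl} derivative of 27 | C=C([C@H](C[C@H]1OC1(C)C)OC(=O)C(C)P(=O)(OCC(F)(F)F)OCC(F)(F)F)[C@@H]1CC=C(C)[C@H](O[Si](C)(C)C(C)(C)C)[C@@H]1OC(=O)[C@H](C)CC
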